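**Retrosynthetic overview**

1. The target is a 5,7,4'-trihydroxy-6,8-diprenylflavone in which C3 and C2' are joined through C9H2–C10H(C11Me2OH)–O, giving the oxepine ring D. The route rests on one feature: the C2–C1' bond is shared by pyranone ring C and ring D, and a 3-alkylchromone has only one ring C hydrogen, at C2.
2. C2–C1' is made last, by intramolecular palladium C–H arylation of C2–H with the ring B bromide carried on the C10 ether oxygen (closes ring D), followed by one deprotection.
3. Ring C comes from a 2-hydroxyaryl ketone and a one-carbon amide acetal. The ketone (C4–C4a bond) comes from lithiated 2,4-diprenyl-1,3,5-tris(methoxymethoxy)benzene and δ-lactone 16.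
4. Lactone 16 comes from L-glutamic acid 5-allyl ester: diazotisation with retention, Mitsunobu inversion with 2-bromo-5-(methoxymethoxy)phenol (O–C10 bond, R at C10), then MeMgBr (C11).
5. Ring order: A (phloroglucinol) and B (4-bromoresorcinol) are bought, ring C forms in step 14, ring D in step 15.

Key step: step 15

Remark: chromone numbering is used (O1, C2, C3, C4=O, C4a, C5–C8, C8a; ring B C1'–C6'; C9 = CH2 on C3, C10 = stereocentre, C11 = CMe2O). The C11 hydroxyl is carried as a TES ether through steps 12–15 because a free hydroxyl at that distance can add to C2 under hot carbonate and open the pyranone, and the distal glutamate carboxyl is carried as an allyl ester because its release must spare the aryl MOM acetal.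

**Route**

Step 1
Reactants: 1 phloroglucinol
Product: 2 1,3,5-tris(methoxymethoxy)benzene
Conditions: NaH (3.6 equiv), MOMCl (3.6 equiv), DMF, 0 °C → rt
Reagents that add atoms: chloromethyl methyl ether (MOMCl), COCCl
Why: Williamson-type O-alkylation of the phenoxides by the hard electrophile MOMCl in DMF should give the tris-acetal, which serves as protection and as the directing group for the three ortho-lithiations that follow.

Step 2
Reactants: 2 1,3,5-tris(methoxymethoxy)benzene; 3 prenyl bromide
Product: 5 1,3,5-tris(methoxymethoxy)-2-(3-methylbut-2-enyl)benzene, via aryllithium 4 (not isolated)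
Conditions: n-BuLi (1.05 equiv), TMEDA, THF, 0 °C; then CuBr·SMe2 (10 mol%), 3 (1.1 equiv), −78 → 0 °C
Reagents that add atoms: none
Why: Directed ortho-metalation at a C–H flanked by two OMOM groups, then copper-catalysed SN2 allylation of the aryl nucleophile at the primary carbon of prenyl bromide.

Step 3
Reactants: 5 1,3,5-tris(methoxymethoxy)-2-(3-methylbut-2-enyl)benzene; 3 prenyl bromide
Product: 7 1,3,5-tris(methoxymethoxy)-2,4-bis(3-methylbut-2-enyl)benzene, via aryllithium 6 (not isolated)
Conditions: n-BuLi (1.05 equiv), TMEDA, THF, 0 °C; then CuBr·SMe2 (10 mol%), 3 (1.1 equiv), −78 → 0 °C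
Reagents that add atoms: none
Why: Second directed ortho-metalation at one of the two equivalent remaining C–H bonds (each still flanked by two OMOM groups) and the same allylation; precoordination of n-BuLi to the acetal oxygens should make ring metalation faster than deprotonation of the benzylic–allylic CH2.

Step 4
Reactants: 8 4-bromoresorcinol
Product: 9 2-bromo-5-(methoxymethoxy)phenol
Conditions: MOMCl (1.0 equiv), i-Pr2NEt (1.1 equiv), CH2Cl2, −20 → 0 °C; chromatography
Reagents that add atoms: chloromethyl methyl ether (MOMCl), COCCl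
Why: Mono-O-alkylation should favour the hydroxyl para to bromine, which is unhindered and not engaged in an O–H···Br contact, so that the hydroxyl ortho to bromine stays free for the Mitsunobu step; the regioisomer and the bis-ether are separable.

Step 5
Reactants: 10 L-glutamic acid 5-allyl ester
Product: 11 (2S)-2-hydroxy-5-oxo-5-(prop-2-enyloxy)pentanoic acid
Conditions: NaNO2 (1.5 equiv), AcOH/H2O, 0 °C → rt
Reagents that add atoms: water, O
Why: Diazotisation of the α-amino acid with neighbouring-group participation: the carboxylate expels N2 to give an α-lactone that water reopens at C2, two inversions that leave the S configuration in place.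

Step 6
Reactants: 11 (2S)-2-hydroxy-5-oxo-5-(prop-2-enyloxy)pentanoic acid
Product: 12 1-methyl 5-prop-2-enyl (2S)-2-hydroxypentanedioate
Conditions: MeI, KHCO3, DMF, rt
Reagents that add atoms: iodomethane, CI
Why: SN2 O-methylation of the carboxylate under bicarbonate esterifies the acid without epimerising C2 or disturbing the allyl ester; the product is used promptly because it can lactonise.

Step 7
Reactants: 12 1-methyl 5-prop-2-enyl (2S)-2-hydroxypentanedioate; 9 2-bromo-5-(methoxymethoxy)phenol
Product: 13 1-methyl 5-prop-2-enyl (2R)-2-[2-bromo-5-(methoxymethoxy)phenoxy]pentanedioate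
Conditions: PPh3, DIAD, THF, 0 °C → rt
Reagents that add atoms: none
Why: Mitsunobu etherification: the acidic ortho-bromophenol displaces the oxyphosphonium group at the ester α-carbon by SN2, which inverts S to R and sets the future C10 stereocentre together with the O–C10 bond.

Step 8
Reactants: 13 1-methyl 5-prop-2-enyl (2R)-2-[2-bromo-5-(methoxymethoxy)phenoxy]pentanedioate
Product: 14 (4R)-4-[2-bromo-5-(methoxymethoxy)phenoxy]-5-methoxy-5-oxopentanoic acid
Conditions: Pd(PPh3)4 (3 mol%), morpholine (3 equiv), THF, rt; aq. citric acid work-up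
Reagents that add atoms: none
Why: Tsuji–Trost deallylation: zerovalent palladium ionises the allyl ester to a π-allyl complex that morpholine captures, while the methyl ester, the MOM acetal and the aryl bromide (slow oxidative addition at room temperature) are left alone.

Step 9
Reactants: 14 (4R)-4-[2-bromo-5-(methoxymethoxy)phenoxy]-5-methoxy-5-oxopentanoic acid
Product: 15 (4R)-4-[2-bromo-5-(methoxymethoxy)phenoxy]-5-hydroxy-5-methylhexanoic acid
Conditions: MeMgBr (5 equiv), THF, −20 → 0 °C; aq. citric acid work-up
Reagents that add atoms: methylmagnesium bromide, C[Mg]Br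
Why: Double Grignard addition to the α-aryloxy methyl ester builds the C11 carbinol while the distal acid is shielded as its magnesium carboxylate; no bond to the stereocentre is broken and the intermediate ketone is expected to add faster than it enolises.

Step 10
Reactants: 15 (4R)-4-[2-bromo-5-(methoxymethoxy)phenoxy]-5-hydroxy-5-methylhexanoic acid
Product: 16 (5R)-5-[2-bromo-5-(methoxymethoxy)phenoxy]-6,6-dimethyloxan-2-one
Conditions: EDC·HCl, DMAP (cat.), CH2Cl2, rt
Reagents that add atoms: none
Why: Carbodiimide (Steglich) lactonisation; the gem-dimethyl carbinol should close readily to the six-membered lactone, which masks the tertiary hydroxyl and turns the acid into an acyl donor.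

Step 11
Reactants: 7 1,3,5-tris(methoxymethoxy)-2,4-bis(3-methylbut-2-enyl)benzene; 16 (5R)-5-[2-bromo-5-(methoxymethoxy)phenoxy]-6,6-dimethyloxan-2-one
Product: 18 (4R)-4-[2-bromo-5-(methoxymethoxy)phenoxy]-5-hydroxy-5-methyl-1-[2,4,6-tris(methoxymethoxy)-3,5-bis(3-methylbut-2-enyl)phenyl]hexan-1-one, via aryllithium 17 (not isolated)
Conditions: 7 (1.3 equiv), n-BuLi (1.2 equiv), TMEDA, THF, 0 °C; then 16 (1.0 equiv), −78 → −20 °C; H2O
Reagents that add atoms: none
Why: Directed ortho-metalation at the last ring A C–H followed by nucleophilic acyl addition to the lactone; the lithium hemiketal alkoxide should persist in the cold, and the di-ortho-oxygenated ketone released on opening is too hindered to take up a second aryllithium, so the C4–C4a bond forms once.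

Step 12
Reactants: 18 (4R)-4-[2-bromo-5-(methoxymethoxy)phenoxy]-5-hydroxy-5-methyl-1-[2,4,6-tris(methoxymethoxy)-3,5-bis(3-methylbut-2-enyl)phenyl]hexan-1-one
Product: 19 (4R)-4-[2-bromo-5-(methoxymethoxy)phenoxy]-5-methyl-5-(triethylsilyloxy)-1-[2,4,6-tris(methoxymethoxy)-3,5-bis(3-methylbut-2-enyl)phenyl]hexan-1-one
Conditions: TESOTf (1.3 equiv), 2,6-lutidine (2 equiv), CH2Cl2, −78 °C
Reagents that add atoms: triethylsilyl trifluoromethanesulfonate, CC[Si](CC)(CC)OS(=O)(=O)C(F)(F)F
Why: Silyl triflate silylation of the tertiary alcohol with a hindered pyridine base; at −78 °C the aryl MOM acetals and the hindered ketone are expected to be left alone.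

Step 13
Reactants: 19 (4R)-4-[2-bromo-5-(methoxymethoxy)phenoxy]-5-methyl-5-(triethylsilyloxy)-1-[2,4,6-tris(methoxymethoxy)-3,5-bis(3-methylbut-2-enyl)phenyl]hexan-1-one
Product: 20 (4R)-4-[2-bromo-5-(methoxymethoxy)phenoxy]-1-[2-hydroxy-4,6-bis(methoxymethoxy)-3,5-bis(3-methylbut-2-enyl)phenyl]-5-methyl-5-(triethylsilyloxy)hexan-1-one
Conditions: MgBr2·OEt2 (2 equiv), Et2O/toluene, 0 °C → rt; aq. NH4Cl
Reagents that add atoms: none
Why: Chelation-controlled Lewis-acid ether cleavage: magnesium held between the ketone oxygen and an ortho acetal oxygen delivers bromide to that OCH2 group, the magnesium phenoxide chelate so formed should shut down cleavage of the second ortho MOM, and the remote MOM and TES ethers have no such chelate.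

Step 14
Reactants: 20 (4R)-4-[2-bromo-5-(methoxymethoxy)phenoxy]-1-[2-hydroxy-4,6-bis(methoxymethoxy)-3,5-bis(3-methylbut-2-enyl)phenyl]-5-methyl-5-(triethylsilyloxy)hexan-1-one
Product: 22 3-[(2R)-2-[2-bromo-5-(methoxymethoxy)phenoxy]-3-methyl-3-(triethylsilyloxy)butyl]-5,7-bis(methoxymethoxy)-6,8-bis(3-methylbut-2-enyl)chromen-4-one, via enaminone 21 (not isolated)
Conditions: Me2NCH(OMe)2 (5 equiv), toluene, 100 °C
Reagents that add atoms: N,N-dimethylformamide dimethyl acetal, COC(OC)N(C)C
Why: Aminomethylenation of the ketone α-CH2 by the amide acetal gives an enaminone whose β-carbon is attacked by the chelated phenol with loss of dimethylamine (addition–elimination), the usual annulation of 2-hydroxyaryl alkyl ketones to 3-alkylchromones, which closes ring C and leaves C2–H as its only hydrogen.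

Step 15
Reactants: 22 3-[(2R)-2-[2-bromo-5-(methoxymethoxy)phenoxy]-3-methyl-3-(triethylsilyloxy)butyl]-5,7-bis(methoxymethoxy)-6,8-bis(3-methylbut-2-enyl)chromen-4-one
Product: 23 5,7,4'-tris(methoxymethyl) ether and C11 triethylsilyl ether of the target (ring D closed, 10R)
Conditions: Pd(OAc)2 (10 mol%), PCy3·HBF4 (20 mol%), PivOH (30 mol%), K2CO3 (3 equiv), dry degassed DMA, 110 °C
Reagents that add atoms: none
Why: Pd(OAc)2 is reduced by the phosphine to zerovalent palladium, which inserts into the C1'–Br bond; pivalate then assists concerted metalation–deprotonation of C2–H, acidified by O1 and the vinylogous carbonyl, and reductive elimination from the eight-membered diorganopalladium species forms C2–C1' (a Heck-type carbopalladation of C2=C3 followed by β-hydride elimination through the palladium enolate would give the same product). The closest known reaction type is the intramolecular direct arylation of heteroarene and chromone C–H bonds by tethered aryl bromides under carbonate–pivalate conditions, which is documented for ring sizes up to seven. Ring D closes by C(sp2)–C(sp2) bond formation in a 7-endo sense with respect to C2=C3, both alkene carbons ending up in the oxepine. No stereocentre is created; C10 lies outside the bonds that change and its hydrogen is not acidic, so the R configuration from step 7 is kept. The step needs site selectivity and must outpace hydrodebromination: ring A has no C–H, C3 is fully substituted and the C9–C10–O tether lets palladium reach only C2, the C11 hydroxyl is silylated so that it can neither add to C2 nor be O-arylated, and an electron-rich bulky phosphine in a dry, degassed medium should favour cyclisation over reduction.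

Step 16
Reactants: 23 5,7,4'-tris(methoxymethyl) ether and C11 triethylsilyl ether of the target
Product: 24 CNP0328977.2, (10R)-5,7,4'-trihydroxy-6,8-bis(3-methylbut-2-enyl)flavone bridged C3–C9H2–C10H[C11(CH3)2OH]–O–C2'
Conditions: 3 M HCl (aq)/MeOH/THF, rt → 40 °C
Reagents that add atoms: none
Why: Acid-catalysed acetal exchange with methanol removes the three MOM groups and solvolyses the tertiary TES ether in one operation; dilute acid and mild warming are chosen so that the prenyl groups should not cyclise onto the neighbouring phenols and C11–OH should not ionise.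

**Compound list**

1 | phloroglucinol | Oc1cc(O)cc(O)c1 | starting material
2 | 1,3,5-tris(methoxymethoxy)benzene | COCOc1cc(OCOC)cc(OCOC)c1 | intermediate
3 | prenyl bromide (1-bromo-3-methylbut-2-ene) | CC(C)=CCBr | starting material
4 | [2,4,6-tris(methoxymethoxy)phenyl]lithium | [Li]c1c(OCOC)cc(OCOC)cc1OCOC | intermediate
5 | 1,3,5-tris(methoxymethoxy)-2-(3-methylbut-2-enyl)benzene | COCOc1cc(OCOC)c(CC=C(C)C)c(OCOC)c1 | intermediate
6 | [2,4,6-tris(methoxymethoxy)-3-(3-methylbut-2-enyl)phenyl]lithium | [Li]c1c(OCOC)cc(OCOC)c(CC=C(C)C)c1OCOC | intermediate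
7 | 1,3,5-tris(methoxymethoxy)-2,4-bis(3-methylbut-2-enyl)benzene | CC(C)=CCc1c(OCOC)cc(OCOC)c(CC=C(C)C)c1OCOC | intermediate
8 | 4-bromoresorcinol | Oc1ccc(Br)c(O)c1 | starting material
9 | 2-bromo-5-(methoxymethoxy)phenol | COCOc1ccc(Br)c(O)c1 | intermediate
10 | L-glutamic acid 5-allyl ester | N[C@@H](CCC(=O)OCC=C)C(=O)O | starting material
11 | (2S)-2-hydroxy-5-oxo-5-(prop-2-enyloxy)pentanoic acid | O[C@@H](CCC(=O)OCC=C)C(=O)O | intermediate
12 | 1-methyl 5-prop-2-enyl (2S)-2-hydroxypentanedioate | O[C@@H](CCC(=O)OCC=C)C(=O)OC | intermediate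
13 | 1-methyl 5-prop-2-enyl (2R)-2-[2-bromo-5-(methoxymethoxy)phenoxy]pentanedioate | COC(=O)[C@@H](CCC(=O)OCC=C)Oc1cc(OCOC)ccc1Br | intermediate
14 | (4R)-4-[2-bromo-5-(methoxymethoxy)phenoxy]-5-methoxy-5-oxopentanoic acid | COC(=O)[C@@H](CCC(=O)O)Oc1cc(OCOC)ccc1Br | intermediate
15 | (4R)-4-[2-bromo-5-(methoxymethoxy)phenoxy]-5-hydroxy-5-methylhexanoic acid | CC(C)(O)[C@@H](CCC(=O)O)Oc1cc(OCOC)ccc1Br | intermediate
16 | (5R)-5-[2-bromo-5-(methoxymethoxy)phenoxy]-6,6-dimethyloxan-2-one | O=C1CC[C@@H](Oc2cc(OCOC)ccc2Br)C(C)(C)O1 | intermediate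
17 | [2,4,6-tris(methoxymethoxy)-3,5-bis(3-methylbut-2-enyl)phenyl]lithium | [Li]c1c(OCOC)c(CC=C(C)C)c(OCOC)c(CC=C(C)C)c1OCOC | intermediate
18 | (4R)-4-[2-bromo-5-(methoxymethoxy)phenoxy]-5-hydroxy-5-methyl-1-[2,4,6-tris(methoxymethoxy)-3,5-bis(3-methylbut-2-enyl)phenyl]hexan-1-one | CC(C)=CCc1c(OCOC)c(CC=C(C)C)c(OCOC)c(C(=O)CC[C@@H](Oc2cc(OCOC)ccc2Br)C(C)(C)O)c1OCOC | intermediate
19 | (4R)-4-[2-bromo-5-(methoxymethoxy)phenoxy]-5-methyl-5-(triethylsilyloxy)-1-[2,4,6-tris(methoxymethoxy)-3,5-bis(3-methylbut-2-enyl)phenyl]hexan-1-one | CC(C)=CCc1c(OCOC)c(CC=C(C)C)c(OCOC)c(C(=O)CC[C@@H](Oc2cc(OCOC)ccc2Br)C(C)(C)O[Si](CC)(CC)CC)c1OCOC | intermediate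
20 | (4R)-4-[2-bromo-5-(methoxymethoxy)phenoxy]-1-[2-hydroxy-4,6-bis(methoxymethoxy)-3,5-bis(3-methylbut-2-enyl)phenyl]-5-methyl-5-(triethylsilyloxy)hexan-1-one | CC(C)=CCc1c(OCOC)c(CC=C(C)C)c(OCOC)c(C(=O)CC[C@@H](Oc2cc(OCOC)ccc2Br)C(C)(C)O[Si](CC)(CC)CC)c1O | intermediate
21 | 2-(dimethylaminomethylidene) derivative of 20 (enaminone; push–pull alkene, geometry not assigned) | CC(C)=CCc1c(OCOC)c(CC=C(C)C)c(OCOC)c(C(=O)C(=CN(C)C)C[C@@H](Oc2cc(OCOC)ccc2Br)C(C)(C)O[Si](CC)(CC)CC)c1O | intermediate
22 | 3-[(2R)-2-[2-bromo-5-(methoxymethoxy)phenoxy]-3-methyl-3-(triethylsilyloxy)butyl]-5,7-bis(methoxymethoxy)-6,8-bis(3-methylbut-2-enyl)chromen-4-one | CC(C)=CCc1c(OCOC)c(CC=C(C)C)c2occ(C[C@H](C(C)(C)O[Si](CC)(CC)CC)Oc3cc(OCOC)ccc3Br)c(=O)c2c1OCOC | intermediate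
23 | 5,7,4'-tris(methoxymethyl) ether and C11 triethylsilyl ether of the target (10R) | CC(C)=CCc1c(OCOC)c(CC=C(C)C)c2oc3c(c(=O)c2c1OCOC)C[C@H](C(C)(C)O[Si](CC)(CC)CC)Oc1cc(OCOC)ccc1-3 | intermediate
24 | CNP0328977.2, (10R)-5,7,4'-trihydroxy-6,8-bis(3-methylbut-2-enyl)flavone with the C3–C9H2–C10H[C(CH3)2OH]–O–C2' bridge | CC(C)=CCc1c(O)c(CC=C(C)C)c2oc3c(c(=O)c2c1O)C[C@H](C(C)(C)O)Oc1cc(O)ccc1-3 | target

**Step count and risks**

Total: 16 steps. Longest linear sequence: 12 steps (10 → 24, steps 5–16). Ring A fragment 7 (steps 1–3) and phenol 9 (step 4) enter at steps 11 and 7.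

Steps most likely to fail:

1. Step 15 (ring D closure). Reductive loss of bromine from the aryl–palladium species may outrun the slow closure of the seven-membered ring, or the catalyst may die before C2–H is cleaved. Fallback from 22: C2 is deprotonated with TMPZnCl·LiCl (THF, 25 °C) to give the chromon-2-ylzinc chloride F1. Addition of Pd(OAc)2 and SPhos (THF, 50 °C) should then close ring D by intramolecular Negishi coupling with the C1'–Br bond. The same C2–C1' bond is formed by transmetalation instead of C–H cleavage at palladium, and the route is rejoined at 23.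

2. Step 11 (aryllithium plus lactone). Proton transfer from the lactone α-CH2 to the hindered aryllithium, or bromine–lithium exchange at ring B, may compete with carbonyl addition. Fallback from 16: reduction with i-Bu2AlH (CH2Cl2, −78 °C) gives the lactol F2. Aryllithium 17 (2.2 equiv, THF, −78 °C) adds to its open hydroxy-aldehyde form to give the diol F3 as a mixture at the new carbinol. Dess–Martin periodinane with NaHCO3 (CH2Cl2, 0 °C) oxidises only the secondary benzylic alcohol and returns to the route at 18.

3. Step 14 (ring C annulation). Condensation at the hindered α-CH2 may be slow, so that O-methylation of the phenol by the amide acetal takes over. Fallback from 20: Claisen C-formylation with NaH and ethyl formate (THF, 0 °C → rt) gives the β-keto aldehyde in its cyclic hemiacetal form, the 2-hydroxychroman-4-one F4 (mixture at C2 and C3). Warming with AcOH in toluene (60 °C) dehydrates it, and the route is rejoined at 22.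

**Further compounds**

F1 | step 15 | {3-[(2R)-2-[2-bromo-5-(methoxymethoxy)phenoxy]-3-methyl-3-(triethylsilyloxy)butyl]-5,7-bis(methoxymethoxy)-6,8-bis(3-methylbut-2-enyl)-4-oxochromen-2-yl}zinc chloride | CC(C)=CCc1c(OCOC)c(CC=C(C)C)c2oc([Zn]Cl)c(C[C@H](C(C)(C)O[Si](CC)(CC)CC)Oc3cc(OCOC)ccc3Br)c(=O)c2c1OCOC
F2 | step 11 | (5R)-5-[2-bromo-5-(methoxymethoxy)phenoxy]-6,6-dimethyloxan-2-ol (anomeric mixture) | OC1CC[C@@H](Oc2cc(OCOC)ccc2Br)C(C)(C)O1
F3 | step 11 | (4R)-4-[2-bromo-5-(methoxymethoxy)phenoxy]-5-methyl-1-[2,4,6-tris(methoxymethoxy)-3,5-bis(3-methylbut-2-enyl)phenyl]hexane-1,5-diol (mixture at C1) | CC(C)=CCc1c(OCOC)c(CC=C(C)C)c(OCOC)c(C(O)CC[C@@H](Oc2cc(OCOC)ccc2Br)C(C)(C)O)c1OCOC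
F4 | step 14 | 3-[(2R)-2-[2-bromo-5-(methoxymethoxy)phenoxy]-3-methyl-3-(triethylsilyloxy)butyl]-2-hydroxy-5,7-bis(methoxymethoxy)-6,8-bis(3-methylbut-2-enyl)chroman-4-one (mixture at C2 and C3) | CC(C)=CCc1c(OCOC)c(CC=C(C)C)c2OC(O)C(C[C@H](C(C)(C)O[Si](CC)(CC)CC)Oc3cc(OCOC)ccc3Br)C(=O)c2c1OCOC
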